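**Retrosynthetic overview**
1. The last bond formed is C5'–C6' of the skipped diene. It comes from a Stille coupling of an (E)-alkenylstannane on the bicyclic core (fragment 1) with an (E)-allylic bromide that already carries ring C, the butenolide (fragment 2).
2. Fragment 1 goes back from the stannane to a terminal alkyne, then to a quaternary aldehyde, then to periodate cleavage of a ring A/ring B diol.
3. Ring A (γ-lactone) and then ring B (oxolane) close in one operation. A carboxylesterase unmasks the acid and the alcohol of an acyclic bis-epoxy diester, and acid then drives two 5-exo epoxide openings with inversion at both tertiary carbons.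
4. The bis-epoxide comes from an achiral dienol ester (geraniol + methyl acetate) by Sharpless asymmetric epoxidation, which sets the first stereocentres, followed by Shi epoxidation.
5. In fragment 2, ring C is made by palladium-catalysed carbonylative lactonisation of a (Z)-3-iodoallylic alcohol, followed by SeO2 (E)-allylic oxidation and bromination. Ring order: C (separately), then A, then B.

Assumption: the SMILES is read as the (2R,5R)-oxolane (side chain and lactone trans) bearing the (2S)-lactone carbon, with both chain alkenes E. Acyclic precursors use decanoate numbering (C1 = ester carbon, C10 = CH2O).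

**Fragment 1**

Step 1
Reactants: 1 geraniol, (2E)-3,7-dimethylocta-2,6-dien-1-ol
Product: 2 geranyl TBS ether, tert-butyl{[(2E)-3,7-dimethylocta-2,6-dien-1-yl]oxy}dimethylsilane
Conditions: TBSCl (1.1 equiv), imidazole (2 equiv), CH2Cl2, 0 °C to rt
Reagents that add atoms: tert-butyldimethylsilyl chloride, CC(C)(C)[Si](C)(C)Cl
Why: Imidazole-promoted silyl ether formation masks the allylic alcohol against SeO2, the Appel reagent and the ester enolate, and no stereocentre is involved.

Step 2
Reactants: 2 geranyl TBS ether
Product: 3 (2E,6E)-8-[(tert-butyldimethylsilyl)oxy]-2,6-dimethylocta-2,6-dien-1-ol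
Conditions: SeO2 (0.1 equiv), t-BuOOH (3 equiv), salicylic acid (0.1 equiv), CH2Cl2, 0 °C to rt; the minor enal is removed by chromatography
Reagents that add atoms: tert-butyl hydroperoxide, CC(C)(C)OO (oxygen passed on through SeO2, O=[Se]=O)
Why: Catalytic SeO2 allylic oxidation (ene reaction then [2,3]-sigmatropic shift) attacks the more electron-rich terminal isopropylidene and oxidises only its (E)-methyl group, because the 2,3-alkene is deactivated by its allylic oxygen.

Step 3
Reactants: 3 (2E,6E)-8-[(tert-butyldimethylsilyl)oxy]-2,6-dimethylocta-2,6-dien-1-ol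
Product: 4 {[(2E,6E)-8-bromo-3,7-dimethylocta-2,6-dien-1-yl]oxy}(tert-butyl)dimethylsilane
Conditions: CBr4 (1.2 equiv), PPh3 (1.25 equiv), CH2Cl2, −20 to 0 °C; used without storage
Reagents that add atoms: carbon tetrabromide, BrC(Br)(Br)Br
Why: The Appel reaction displaces the primary alkoxyphosphonium by bromide in a direct SN2 step, so neither allylic transposition nor E/Z loss occurs and the silyl ether survives the neutral medium.

Step 4
Reactants: 4 allylic bromide; 5 methyl acetate
Product: 7 methyl (4E,8E)-10-[(tert-butyldimethylsilyl)oxy]-4,8-dimethyldeca-4,8-dienoate, via lithium enolate of methyl acetate 6 (not isolated)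
Conditions: LiN(iPr)2 (1.5 equiv), 5 (1.6 equiv), THF, −78 °C, 30 min; then 4, DMPU (3 equiv), −78 to −30 °C
Reagents that add atoms: none
Why: Ester enolate alkylation (SN2) of a very reactive primary allylic bromide is faster at low temperature than Claisen self-condensation, and it adds the two carbons that become C1 and C2 of the lactone.

Step 5
Reactants: 7 methyl (4E,8E)-10-[(tert-butyldimethylsilyl)oxy]-4,8-dimethyldeca-4,8-dienoate
Product: 8 methyl (4E,8E)-10-hydroxy-4,8-dimethyldeca-4,8-dienoate
Conditions: HF·pyridine, extra pyridine, THF, 0 °C to rt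
Reagents that add atoms: none
Why: Fluoride-driven desilylation under buffered, non-basic conditions frees the allylic alcohol without saponifying the methyl ester or moving either alkene.

Step 6
Reactants: 8 methyl (4E,8E)-10-hydroxy-4,8-dimethyldeca-4,8-dienoate
Product: 9 methyl (4E)-7-[(2S,3S)-3-(hydroxymethyl)-2-methyloxiran-2-yl]-4-methylhept-4-enoate
Conditions: Ti(OiPr)4 (10 mol %), L-(+)-diethyl tartrate (12 mol %), t-BuOOH (2 equiv, decane), 4 Å molecular sieves, CH2Cl2, −20 °C
Reagents that add atoms: tert-butyl hydroperoxide, CC(C)(C)OO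
Why: In the Katsuki–Sharpless asymmetric epoxidation the tetravalent titanium–L-(+)-tartrate catalyst binds the allylic alcohol and delivers oxygen to one face of the 8,9-alkene only, setting the first two stereocentres as (8S,9S) just as for geraniol itself (about 95% ee), while the isolated 4,5-alkene and the ester are untouched.

Step 7
Reactants: 9 epoxy alcohol
Product: 10 methyl (4E)-7-[(2S,3S)-3-(acetoxymethyl)-2-methyloxiran-2-yl]-4-methylhept-4-enoate
Conditions: Ac2O (1.3 equiv), Et3N (1.5 equiv), DMAP (5 mol %), CH2Cl2, 0 °C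
Reagents that add atoms: acetic anhydride, CC(=O)OC(C)=O
Why: DMAP-catalysed acylation caps the epoxy alcohol so that it can neither undergo Payne rearrangement nor be oxidised in the basic peroxymonosulfate medium of step 8, and the acetate is chosen because the hydrolase of step 9 removes it together with the methyl ester.

Step 8
Reactants: 10 epoxy acetate
Product: 11 methyl 3-[(2R,3R)-3-{2-[(2S,3S)-3-(acetoxymethyl)-2-methyloxiran-2-yl]ethyl}-2-methyloxiran-2-yl]propanoate
Conditions: D-fructose-derived Shi ketone (1,2:4,5-di-O-isopropylidene-β-D-erythro-2,3-hexodiulo-2,6-pyranose, 30 mol %), KHSO5 (as 2KHSO5·KHSO4·K2SO4, 1.4 equiv) and K2CO3 added in parallel, Bu4NHSO4 (4 mol %), MeCN/CH2(OMe)2/aq Na2B4O7 buffer (pH 10.5), 0 °C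
Reagents that add atoms: potassium peroxymonosulfate KHSO5, [K+].[O-]S(=O)(=O)OO (oxygen passed on through the dioxirane of the ketone catalyst)
Why: In the Shi asymmetric epoxidation the chiral dioxirane attacks the only remaining alkene, an (E)-trisubstituted one, through the spiro transition state to give the (4R,5R)-epoxide (dr about 10–20:1), and because two independent catalysts have now acted the wrong enantiomer ends up mostly in a separable diastereomer.

Step 9
Reactants: 11 bis-epoxy diester
Product: 14 (5S)-5-{(2R,5R)-5-[(1S)-1,2-dihydroxyethyl]-5-methyloxolan-2-yl}-5-methyloxolan-2-one, via bis-epoxy hydroxy acid 12 (not isolated), via hydroxylactone epoxy alcohol 13 (not isolated)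
Conditions: pig liver esterase (a carboxylesterase, serine hydrolase class, EC 3.1.1.1), KH2PO4/K2HPO4 buffer pH 7.4, acetone (10% v/v), 30 °C; bring to pH 4 with citric acid at 0 °C, extract with EtOAc; then camphorsulfonic acid (10 mol %), CH2Cl2, 0 °C to rt; diastereomers removed by chromatography
Reagents that add atoms: water, O
Why: The carboxylesterase cleaves the methyl ester and the primary acetate at neutral pH without touching either epoxide, and the freed acid then starts a Brønsted-acid epoxide-opening cascade of two 5-exo-tet cyclisations at the tertiary epoxide carbons, in which carboxyl attack at C4 with inversion (R to S) closes ring A and leaves the C5 carbinol (R) untouched, whose hydroxyl then attacks C8 with inversion (S to R) to close ring B as the 2,5-trans oxolane.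

Step 10
Reactants: 14 ring A/ring B diol
Product: 15 (2R,5R)-2-methyl-5-[(2S)-2-methyl-5-oxooxolan-2-yl]oxolane-2-carbaldehyde
Conditions: NaIO4 (1.5 equiv), THF/H2O (2:1), 0 °C to rt
Reagents that add atoms: none
Why: Malaprade glycol cleavage removes C10 and erases the now superfluous C9 carbinol centre, giving an aldehyde whose alpha carbon is quaternary and therefore cannot epimerise.

Step 11
Reactants: 15 aldehyde
Product: 16 (5S)-5-[(2R,5R)-5-ethynyl-5-methyloxolan-2-yl]-5-methyloxolan-2-one
Conditions: dimethyl (1-diazo-2-oxopropyl)phosphonate (1.4 equiv), K2CO3 (2 equiv), MeOH, 0 °C to rt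
Reagents that add atoms: dimethyl (1-diazo-2-oxopropyl)phosphonate, COP(=O)(OC)C(=[N+]=[N-])C(C)=O (supplies the terminal alkyne carbon)
Why: The Ohira–Bestmann variant of the Seyferth–Gilbert homologation turns the non-enolisable aldehyde into the terminal alkyne under mild carbonate conditions that the γ-lactone tolerates (any methanolysed material recloses on work-up) and that leave the three stereocentres alone.

Step 12
Reactants: 16 alkyne
Product: 17 (5S)-5-methyl-5-{(2R,5R)-5-methyl-5-[(E)-2-(tributylstannyl)ethenyl]oxolan-2-yl}oxolan-2-one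
Conditions: Bu3SnH (1.3 equiv, slow addition), PdCl2(PPh3)2 (3 mol %), THF, 0 °C to rt; chromatography on Et3N-washed silica
Reagents that add atoms: tributyltin hydride, CCCC[SnH](CCCC)CCCC
Why: Palladium-catalysed syn-hydrostannation places tin on the terminal carbon, away from the fully substituted propargylic centre, so the (E)-β-alkenylstannane is formed essentially alone.

**Fragment 2**

Step 13
Reactants: 18 tert-butyldimethyl(prop-2-yn-1-yloxy)silane; 19 5-bromo-2-methylpent-2-ene
Product: 21 tert-butyldimethyl[(7-methyloct-6-en-2-yn-1-yl)oxy]silane, via lithium acetylide 20 (not isolated)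
Conditions: n-BuLi (1.05 equiv), THF, −78 °C; then 19, DMPU (4 equiv), −78 °C to 40 °C
Reagents that add atoms: none
Why: Acetylide alkylation (SN2) of a primary bromide in a dipolar co-solvent outruns elimination and joins the two achiral pieces without creating any stereocentre.

Step 14
Reactants: 21 silyl enynyl ether
Product: 22 7-methyloct-6-en-2-yn-1-ol
Conditions: Bu4NF (1.1 equiv), THF, 0 °C to rt
Reagents that add atoms: none
Why: Fluoride-mediated desilylation frees the propargylic hydroxyl that must direct the next step.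

Step 15
Reactants: 22 7-methyloct-6-en-2-yn-1-ol
Product: 24 (2Z)-3-iodo-7-methylocta-2,6-dien-1-ol, via cyclic alkenylaluminate 23 (not isolated)
Conditions: NaAlH2(OCH2CH2OMe)2 (1.5 equiv), Et2O, 0 °C to rt; then I2 (excess), THF, −78 to 0 °C
Reagents that add atoms: iodine, II
Why: Hydroxyl-directed trans-hydroalumination puts aluminium on C3 inside a five-membered O–Al chelate, and iodinolysis with retention gives only the (Z)-3-iodoallylic alcohol, with iodine cis to CH2OH as the lactonisation requires.

Step 16
Reactants: 24 (2Z)-3-iodo-7-methylocta-2,6-dien-1-ol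
Product: 25 3-(4-methylpent-3-en-1-yl)furan-2(5H)-one
Conditions: Pd(PPh3)4 (5 mol %), K2CO3 (2 equiv), CO (1 atm), THF, 50 °C
Reagents that add atoms: carbon monoxide, [C-]#[O+]
Why: In this palladium-catalysed carbonylative lactonisation, oxidative addition of zerovalent palladium and CO insertion give an acylpalladium that the cis hydroxymethyl group traps at once, closing ring C much faster than the trisubstituted alkene could insert.

Step 17
Reactants: 25 3-(4-methylpent-3-en-1-yl)furan-2(5H)-one
Product: 26 3-[(3E)-5-hydroxy-4-methylpent-3-en-1-yl]furan-2(5H)-one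
Conditions: SeO2 (0.2 equiv), t-BuOOH (2.5 equiv), CH2Cl2, 0 °C to rt; the minor enal is removed by chromatography
Reagents that add atoms: tert-butyl hydroperoxide, CC(C)(C)OO (oxygen passed on through SeO2, O=[Se]=O)
Why: SeO2 allylic oxidation (ene reaction then [2,3]-shift) selects the electron-rich isopropylidene over the electron-poor butenolide alkene and oxidises only the (E)-methyl group, fixing the E geometry of the trisubstituted alkene.

Step 18
Reactants: 26 allylic alcohol
Product: 27 3-[(3E)-5-bromo-4-methylpent-3-en-1-yl]furan-2(5H)-one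
Conditions: CBr4 (1.2 equiv), PPh3 (1.25 equiv), CH2Cl2, −20 to 0 °C; used promptly
Reagents that add atoms: carbon tetrabromide, BrC(Br)(Br)Br
Why: The Appel reaction converts the primary allylic alcohol into the bromide by direct SN2 displacement under neutral conditions that neither isomerise the alkene nor harm the butenolide.

**Union**

Step 19
Reactants: 17 (E)-alkenylstannane; 27 allylic bromide
Product: 28 3-[(3E,6E)-4-methyl-7-{(2R,5R)-2-methyl-5-[(2S)-2-methyl-5-oxooxolan-2-yl]oxolan-2-yl}hepta-3,6-dien-1-yl]furan-2(5H)-one (target)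
Conditions: Pd2(dba)3 (2.5 mol %), AsPh3 (10 mol %), degassed THF, rt to 45 °C
Reagents that add atoms: none
Why: In this Migita–Kosugi–Stille allyl–alkenyl cross-coupling, zerovalent palladium ionises the primary allylic bromide, the alkenylstannane transmetallates with retention, and reductive elimination occurs at the less hindered CH2 terminus, giving the skipped (3E,6E)-diene under neutral conditions that spare both lactones and all three stereocentres.

**Compound list**
1 | geraniol, (2E)-3,7-dimethylocta-2,6-dien-1-ol | CC(C)=CCC/C(C)=C/CO | starting material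
2 | geranyl TBS ether | CC(C)=CCC/C(C)=C/CO[Si](C)(C)C(C)(C)C | intermediate
3 | (2E,6E)-8-[(tert-butyldimethylsilyl)oxy]-2,6-dimethylocta-2,6-dien-1-ol | OC/C(C)=C/CC/C(C)=C/CO[Si](C)(C)C(C)(C)C | intermediate
4 | {[(2E,6E)-8-bromo-3,7-dimethylocta-2,6-dien-1-yl]oxy}(tert-butyl)dimethylsilane | BrC/C(C)=C/CC/C(C)=C/CO[Si](C)(C)C(C)(C)C | intermediate
5 | methyl acetate | COC(C)=O | starting material
6 | lithium enolate of methyl acetate | [Li+].C=C([O-])OC | intermediate
7 | methyl (4E,8E)-10-[(tert-butyldimethylsilyl)oxy]-4,8-dimethyldeca-4,8-dienoate | COC(=O)CC/C(C)=C/CC/C(C)=C/CO[Si](C)(C)C(C)(C)C | intermediate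
8 | methyl (4E,8E)-10-hydroxy-4,8-dimethyldeca-4,8-dienoate | COC(=O)CC/C(C)=C/CC/C(C)=C/CO | intermediate
9 | methyl (4E)-7-[(2S,3S)-3-(hydroxymethyl)-2-methyloxiran-2-yl]-4-methylhept-4-enoate | COC(=O)CC/C(C)=C/CC[C@]1(C)O[C@H]1CO | intermediate
10 | methyl (4E)-7-[(2S,3S)-3-(acetoxymethyl)-2-methyloxiran-2-yl]-4-methylhept-4-enoate | COC(=O)CC/C(C)=C/CC[C@]1(C)O[C@H]1COC(C)=O | intermediate
11 | methyl 3-[(2R,3R)-3-{2-[(2S,3S)-3-(acetoxymethyl)-2-methyloxiran-2-yl]ethyl}-2-methyloxiran-2-yl]propanoate | COC(=O)CC[C@@]1(C)O[C@@H]1CC[C@]2(C)O[C@H]2COC(C)=O | intermediate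
12 | 3-[(2R,3R)-3-{2-[(2S,3S)-3-(hydroxymethyl)-2-methyloxiran-2-yl]ethyl}-2-methyloxiran-2-yl]propanoic acid | OC(=O)CC[C@@]1(C)O[C@@H]1CC[C@]2(C)O[C@H]2CO | intermediate
13 | (5S)-5-{(1R)-1-hydroxy-3-[(2S,3S)-3-(hydroxymethyl)-2-methyloxiran-2-yl]propyl}-5-methyloxolan-2-one | C[C@]1(CCC(=O)O1)[C@H](O)CC[C@]2(C)O[C@H]2CO | intermediate
14 | (5S)-5-{(2R,5R)-5-[(1S)-1,2-dihydroxyethyl]-5-methyloxolan-2-yl}-5-methyloxolan-2-one | OC[C@H](O)[C@@]1(C)CC[C@H]([C@]2(C)CCC(=O)O2)O1 | intermediate
15 | (2R,5R)-2-methyl-5-[(2S)-2-methyl-5-oxooxolan-2-yl]oxolane-2-carbaldehyde | O=C[C@@]1(C)CC[C@H]([C@]2(C)CCC(=O)O2)O1 | intermediate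
16 | (5S)-5-[(2R,5R)-5-ethynyl-5-methyloxolan-2-yl]-5-methyloxolan-2-one | C#C[C@@]1(C)CC[C@H]([C@]2(C)CCC(=O)O2)O1 | intermediate
17 | (5S)-5-methyl-5-{(2R,5R)-5-methyl-5-[(E)-2-(tributylstannyl)ethenyl]oxolan-2-yl}oxolan-2-one | CCCC[Sn](CCCC)(CCCC)/C=C/[C@@]1(C)CC[C@H]([C@]2(C)CCC(=O)O2)O1 | intermediate
18 | tert-butyldimethyl(prop-2-yn-1-yloxy)silane | C#CCO[Si](C)(C)C(C)(C)C | starting material
19 | 5-bromo-2-methylpent-2-ene | CC(C)=CCCBr | starting material
20 | lithium acetylide of 18 | [Li]C#CCO[Si](C)(C)C(C)(C)C | intermediate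
21 | tert-butyldimethyl[(7-methyloct-6-en-2-yn-1-yl)oxy]silane | CC(C)=CCCC#CCO[Si](C)(C)C(C)(C)C | intermediate
22 | 7-methyloct-6-en-2-yn-1-ol | CC(C)=CCCC#CCO | intermediate
23 | sodium 2,2-bis(2-methoxyethoxy)-3-(4-methylpent-3-en-1-yl)-2,5-dihydro-1,2-oxaluminol-2-uide (five-membered O–Al–C=C chelate) | [Na+].COCCO[Al-]1(OCCOC)OCC=C1CCC=C(C)C | intermediate
24 | (2Z)-3-iodo-7-methylocta-2,6-dien-1-ol | CC(C)=CCC/C(I)=C/CO | intermediate
25 | 3-(4-methylpent-3-en-1-yl)furan-2(5H)-one | CC(C)=CCCC1=CCOC1=O | intermediate
26 | 3-[(3E)-5-hydroxy-4-methylpent-3-en-1-yl]furan-2(5H)-one | OC/C(C)=C/CCC1=CCOC1=O | intermediate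
27 | 3-[(3E)-5-bromo-4-methylpent-3-en-1-yl]furan-2(5H)-one | BrC/C(C)=C/CCC1=CCOC1=O | intermediate
28 | 3-[(3E,6E)-4-methyl-7-{(2R,5R)-2-methyl-5-[(2S)-2-methyl-5-oxooxolan-2-yl]oxolan-2-yl}hepta-3,6-dien-1-yl]furan-2(5H)-one | C/C(=C\CCC1=CCOC1=O)C/C=C/[C@@]1(C)CC[C@H]([C@]2(C)CCC(=O)O2)O1 | target

**Totals.** Total step count: 19. Longest linear sequence: 13 (steps 1–12, then 19). Fragment 2 takes 6 steps (13–18) before the union.

**The three steps most likely to fail**

Step 19 (Stille union). The 2-methyl-substituted π-allylpalladium could isomerise and erode the E geometry of the trisubstituted alkene. It could also couple at the branched terminus, or the stannane could protodestannylate.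
The fallback sets out from alkyne 16 (bypassing step 12) and bromide 27, and it avoids π-allyl chemistry altogether. A coupling mediated by monovalent copper (CuI, NaI, Cs2CO3, DMF, rt) joins the sp carbon to the allylic CH2 in an SN2 sense and gives the skipped enyne F1. Ruthenium-catalysed trans-hydrosilylation ((EtO)3SiH, [Cp*Ru(MeCN)3]PF6 5 mol %, CH2Cl2, 0 °C) gives the (Z)-alkenyltriethoxysilane F2; its regioisomer would serve equally well. Protodesilylation with retention (AgF, THF/MeOH/H2O, dark, rt) leaves the E-alkene and comes back to the route at target 28.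

Step 9 (esterase hydrolysis and cascade). The esterase may be slow on the γ-branched methyl ester, or the epoxides may suffer during long exposure to water.
The fallback sets out from 11. A lipase (triacylglycerol hydrolase class, immobilised Candida antarctica lipase B) in MTBE with methanol at 30 °C removes only the primary acetate by transesterification. The methyl ester merely exchanges with itself, and the product is the bis-epoxy hydroxy methyl ester F3. Camphorsulfonic acid (10 mol %) in CH2Cl2 containing one equivalent of water then runs the cascade with the ester carbonyl, rather than a free acid, as the first nucleophile. The dialkoxycarbenium ion is hydrolysed to the lactone, the inversions at C4 and C8 are the same, and the route is rejoined at diol 14.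

Step 17 (SeO2 oxidation next to a butenolide). Conversion may be low, over-oxidation to the enal may dominate, or selenium residues may be hard to remove.
The fallback sets out from 25 and rebuilds the alkene instead of oxidising it. Chemoselective ozonolysis of the electron-rich alkene (O3, CH2Cl2, −78 °C, dye end-point, then Me2S) gives the aldehyde F4. A Wittig reaction with the stabilised ylide 2-(triphenylphosphoranylidene)propanal (toluene, 80 °C) gives the (E)-enal F5. Luche reduction (NaBH4, CeCl3·7H2O, MeOH, −40 °C) then reduces only the aldehyde and returns to the route at allylic alcohol 26.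

**Further compounds**
F1 | step 19 | 3-[(3E)-4-methyl-7-{(2R,5R)-2-methyl-5-[(2S)-2-methyl-5-oxooxolan-2-yl]oxolan-2-yl}hept-3-en-6-yn-1-yl]furan-2(5H)-one | C/C(=C\CCC1=CCOC1=O)CC#C[C@@]1(C)CC[C@H]([C@]2(C)CCC(=O)O2)O1
F2 | step 19 | 3-[(3E,6Z)-4-methyl-7-{(2R,5R)-2-methyl-5-[(2S)-2-methyl-5-oxooxolan-2-yl]oxolan-2-yl}-6-(triethoxysilyl)hepta-3,6-dien-1-yl]furan-2(5H)-one | CCO[Si](OCC)(OCC)/C(C/C(C)=C/CCC1=CCOC1=O)=C\[C@@]1(C)CC[C@H]([C@]2(C)CCC(=O)O2)O1
F3 | step 9 | methyl 3-[(2R,3R)-3-{2-[(2S,3S)-3-(hydroxymethyl)-2-methyloxiran-2-yl]ethyl}-2-methyloxiran-2-yl]propanoate | COC(=O)CC[C@@]1(C)O[C@@H]1CC[C@]2(C)O[C@H]2CO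
F4 | step 17 | 3-(2-oxo-2,5-dihydrofuran-3-yl)propanal | O=CCCC1=CCOC1=O
F5 | step 17 | (2E)-2-methyl-5-(2-oxo-2,5-dihydrofuran-3-yl)pent-2-enal | O=C/C(C)=C/CCC1=CCOC1=O
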